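| setting | south | north | gamma | delta | theta | zeta |
|---|---|---|---|---|---|---|
| left-handed substrate | 0.10 M | 0.10 M | 0.10 M | 0.10 M | 0.10 M | 0.10 M |
| right-handed substrate | 0.10 M | 0.10 M | 0.10 M | 0.10 M | 0.10 M | 0.10 M |
| reagent | 2.7 equiv | 6 equiv | 4.00 equiv | 4.00 equiv | 4.00 equiv | 4.00 equiv |
| temperature | 85 °C | 110 °C | 130 °C |  | 110 °C | 90 °C |
| remark | run made earlier | run made earlier |  | at 90 °C until 10 h, from then on at 130 °C |  |  |
| time |  |  | 20 h | 20 h | 20 h | 20 h |

| run | time / h | left-handed product / % | right-handed product / % |
|---|---|---|---|
| south | 20.0 | 15.0 | 8.1 |
| south | 50.0 | 26.4 | 17.5 |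
| south | 96.0 | 35.7 | 26.4 |
| south | 144 | 39.6 | 32.7 |
| south | 192 | 42.7 | 37.4 |
| north | 5.00 | 42.7 | 24.9 |
| north | 15.0 | 50.1 | 44.2 |
| north | 25.0 | 50.4 | 48.5 |
| north | 40.0 | 49.9 | 50.1 |
| north | 60.0 | 49.8 | 50.6 |

(readings scatter by 0.5 percentage points)

- reagent is single-handed; left-handed substrate and right-handed substrate are mirror images of each other, charged as a racemate, each of them at the stated concentration
- an excess is the difference of the two amounts in percent of their sum
- an excess is below zero if the other one leads
- the handed part of reagent does not stay in what it makes, so the products of the two hands are mirror images too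

* the best flask by excess of left-handed product over right-handed product; "all alike" if 1.5 percentage points covers them all (gamma / delta / theta / zeta / all alike)
* excess of left-handed product over right-handed product at the end, gamma
* excess of left-handed product over right-handed product at the end, delta
* excess of left-handed product over right-handed product at the end, theta
* excess of left-handed product over right-handed product at the end, zeta

A percent in these tables counts both substrates together, so each hand owns half of the scale, and you reckon better with what is unmade than with what is made. Let u_L be the fraction of the left-handed half not yet present as left-handed product, that is, one minus twice the reading, and let u_R be the same for the right hand.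

How unequal are the hands? At the first south reading u_L is 0.700 and u_R is 0.838. That gives 2.02 for s, the ratio of ln u_L to ln u_R, your selectivity factor. The second south reading gives 1.74, so these readings show no constant s, and you carry the early value, a reading with its scatter.

How far does a flask get by the asked time? Treat the left hand as pseudo-first-order, with its rate constant proportional to the charged reagent. The first readings give 0.0178 h⁻¹ in the south run and 0.385 h⁻¹ in the north run. Per equivalent, that is a factor of 9.71 between their temperatures. Interpolating the logarithm of that factor to zeta gives u_L = 0.435. Scaling the north rate to theta's reagent gives u_L = 0.00591.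

What excess remains? Here u_R is u_L raised to the power one over s, and the excess is u_R minus u_L, divided by 2 minus both. My reckoning gives zeta 25.1% and theta 3.80%, which is less than zeta. As both u approach zero, the excess goes with them, so I expect gamma and delta, which end at 130 °C, near zero.

The forecast names zeta, with gamma 0%, delta 0%, theta 4% and zeta 33%: “Zeta is best, because it stops early.” Its zeta figure is higher than my reckoning.

The flasks give gamma 0%, delta 0.177%, theta 4.74% and zeta 28.5%, so zeta has a higher excess than the other flasks.

    reagent + left-handed substrate → left-handed product (k = 3.50 × 10⁻⁵ M⁻¹ s⁻¹, Ea = 106 kJ mol⁻¹)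
    reagent + right-handed substrate → right-handed product (k = 1.30 × 10⁻⁵ M⁻¹ s⁻¹, Ea = 84.0 kJ mol⁻¹)
    left-handed substrate ⇌ right-handed substrate (k = 9.10 × 10⁻⁶ s⁻¹, Ea = 114 kJ mol⁻¹)
    left-handed product ⇌ right-handed product (k = 3.70 × 10⁻⁶ s⁻¹, Ea = 118 kJ mol⁻¹)
    (constants at 90 °C)

Take the right-handed product in each flask at the asked time, with the carried s. Zeta then reckons to 25.8% against its 28.5%, at 43.9% conversion. Theta, the second flask, reckons to 6.28% against its 4.74%, at 91.0% conversion. The path from reagent and right-handed substrate to right-handed product is the main reason zeta's excess stays this low: zeta without that path stands at 74.7%, not 28.5%.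

The numbers in the tables are simulated for an exercise; the scatter is artificial.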